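## Retrosynthetic overview

1. The aldehyde is added last by ortho-formylation of a resorcinol whose two free ring positions are equivalent; the arene comes from 3,5-dihydroxybenzoic acid and is joined to the terpenoid part through an aryl alkyne.
2. The C9 quaternary centre and the C1=C10 alkene come from conjugate methylation of a ring A/ring B alkylidene ketone, trapping of the regiodefined enolate as an enol triflate, and formate reduction.
3. Ring B (formed second) is closed by a gold-catalysed 6-exo-dig carbocyclisation of a silyl enol ether onto the aryl alkyne; the chain carrying C8 comes from (R)-α-methyl-γ-butyrolactone and is attached by conjugate addition.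
4. Ring A (the first carbocycle) comes from achiral 4,4-dimethylcyclohexa-2,5-dienone: a catalytic enantioselective conjugate borylation/oxidation breaks its symmetry and sets C3, which then relays to C5 and C9.

Notation: decalin locants are C1 (=CH), C2, C3 (carbinol), C4 (CMe2), C5 (ring-fusion CH), C6, C7, C8 (CHMe), C9 (quaternary), C10 (ring-fusion sp2). The target is (3R,5R,8R,9S), with 3-OH, H5, 8-Me and 9-Me on one face and CH2Ar on the other. TBS = tert-butyldimethylsilyl. Ar = 2,6-bis(TBSO)-4-(TBSOCH2)phenyl.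

Assumption: compounds 1, 5 and 9 and all reagents are purchased, and each chiral ligand is used as the enantiomer that gives the stated configuration.

## Route

Step 1
Reactants: 1 4,4-dimethylcyclohexa-2,5-dien-1-one
Product: 3 (5R)-5-hydroxy-4,4-dimethylcyclohex-2-en-1-one, via boronate 2 (not isolated)
Conditions: CuCl (3 mol%), NaOt-Bu (6 mol%), (R)-1-[(SP)-2-(diphenylphosphino)ferrocenyl]ethyldicyclohexylphosphine (3.3 mol%), B2pin2 (1.0 equiv), MeOH (2 equiv), THF, −40 °C; then NaBO3·4H2O, THF/H2O, 0 °C to rt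
Reagents that add atoms: bis(pinacolato)diboron CC1(C)OB(OC1(C)C)B1OC(C)(C)C(C)(C)O1 (boryl group of 2); sodium perborate [Na+].[O-]OB=O (hydroxyl oxygen of 3)
Why: Proposed new method: a chiral phosphine–copper boryl adds to one of the two homotopic enone arms of the symmetric dienone, the ligand pocket fixing the new centre as R; methanol protonates the copper enolate and perborate converts C–B into C–OH with retention; the closest known reaction type is the copper-catalysed asymmetric β-borylation of cyclic enones.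

Step 2
Reactants: 3 (5R)-5-hydroxy-4,4-dimethylcyclohex-2-en-1-one
Product: 4 (5R)-5-(tert-butyldimethylsilyloxy)-4,4-dimethylcyclohex-2-en-1-one
Conditions: TBSOTf, 2,6-lutidine, CH2Cl2, −78 to 0 °C
Reagents that add atoms: tert-butyldimethylsilyl triflate CC(C)(C)[Si](C)(C)OS(=O)(=O)C(F)(F)F
Why: Silylation of a hindered neopentyl-type alcohol with a silyl triflate and a weak base avoids retro-oxa-Michael loss of the β-oxygen; no stereocentre is touched.

Step 3
Reactants: 5 3,5-dihydroxybenzoic acid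
Product: 6 4-bromo-3,5-dihydroxybenzoic acid
Conditions: Br2 (1.0 equiv), aq. HCl, 100 °C
Reagents that add atoms: bromine BrBr
Why: Electrophilic aromatic bromination; in hot aqueous acid the halogen settles at the doubly activated position between the two hydroxyls, away from the carboxyl.

Step 4
Reactants: 6 4-bromo-3,5-dihydroxybenzoic acid
Product: 7 2-bromo-5-(hydroxymethyl)benzene-1,3-diol
Conditions: BH3·SMe2 (4 equiv), THF, 0 °C to reflux; MeOH quench
Reagents that add atoms: none
Why: Borane reduces the carboxylic acid chemoselectively to the benzylic alcohol and leaves the aryl bromide intact.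

Step 5
Reactants: 7 2-bromo-5-(hydroxymethyl)benzene-1,3-diol
Product: 8 2-bromo-1,3-bis(tert-butyldimethylsilyloxy)-5-[(tert-butyldimethylsilyloxy)methyl]benzene (ArBr)
Conditions: TBSCl (3.5 equiv), imidazole, DMF, rt
Reagents that add atoms: tert-butyldimethylsilyl chloride CC(C)(C)[Si](C)(C)Cl
Why: Exhaustive silylation gives fluoride-labile protection, so the final deprotection needs no acid that could cyclise a phenol onto the C1=C10 alkene.

Step 6
Reactants: 9 (3R)-3-methyloxolan-2-one
Product: 10 (3R)-3-methyloxolan-2-ol (anomer mixture)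
Conditions: i-Bu2AlH (1.1 equiv), CH2Cl2, −78 °C
Reagents that add atoms: none
Why: Partial reduction of a lactone stops at the lactol because the tetrahedral aluminate is stable at low temperature; the α-methyl centre is untouched.

Step 7
Reactants: 10 (3R)-3-methyloxolan-2-ol
Product: 11 (3R)-3-methylpent-4-yn-1-ol
Conditions: dimethyl (1-diazo-2-oxopropyl)phosphonate, K2CO3, MeOH, 0 °C to rt
Reagents that add atoms: dimethyl (1-diazo-2-oxopropyl)phosphonate COP(=O)(OC)C(=[N+]=[N-])C(C)=O
Why: Seyferth–Gilbert homologation (Ohira–Bestmann variant) of the open hydroxy-aldehyde tautomer gives the terminal alkyne; carbonate in methanol at 0 °C does not epimerise the unactivated α-methyl centre appreciably.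

Step 8
Reactants: 8 ArBr; 11 (3R)-3-methylpent-4-yn-1-ol
Product: 12 (3R)-5-Ar-3-methylpent-4-yn-1-ol
Conditions: Pd(PhCN)2Cl2 (3 mol%), P(t-Bu)3 (6 mol%), CuI (2 mol%), i-Pr2NH, 1,4-dioxane, rt to 45 °C
Reagents that add atoms: none
Why: Sonogashira coupling; the bulky electron-rich phosphine allows oxidative addition into the electron-rich, doubly ortho-substituted aryl bromide.

Step 9
Reactants: 12 (3R)-5-Ar-3-methylpent-4-yn-1-ol
Product: 13 (3R)-5-Ar-1-iodo-3-methylpent-4-yne
Conditions: I2, PPh3, imidazole, CH2Cl2, 0 °C to rt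
Reagents that add atoms: iodine II
Why: Appel-type iodination of the primary alcohol by SN2 displacement of an alkoxyphosphonium; no free electrophilic iodine is left to attack the electron-rich arene.

Step 10
Reactants: 13 (3R)-5-Ar-1-iodo-3-methylpent-4-yne; 4 (5R)-5-(tert-butyldimethylsilyloxy)-4,4-dimethylcyclohex-2-en-1-one
Product: 15 trimethylsilyl enol ether of (3R,5R)-3-(TBSO)-4,4-dimethyl-5-[(3R)-5-Ar-3-methylpent-4-ynyl]cyclohexanone (C1=C10 enol ether), via Grignard reagent 14 (not isolated)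
Conditions: Mg, THF, rt; then CuBr·SMe2 (10 mol%), TMSCl (2 equiv), HMPA (2 equiv), THF, −78 °C, add 4; Et3N, pentane work-up
Reagents that add atoms: magnesium [Mg] (in 14); chlorotrimethylsilane C[Si](C)(C)Cl
Why: Copper-catalysed, chlorosilane-accelerated conjugate addition of a Grignard reagent; the chain enters C5 axially on the half-chair that keeps the C3 silyloxy group pseudoequatorial, so it ends trans to that group (5R), and the enolate is trapped regiospecifically at C1=C10.

Step 11
Reactants: 15 trimethylsilyl enol ether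
Product: 17 (3R,5S,8R)-9-(ArCH2)-3-(TBSO)-4,4,8-trimethyl-Δ9(10)-octal-1-one (tetrasubstituted enone), via benzylidene ketone 16 (not isolated)
Conditions: Ph3PAuCl (5 mol%), AgBF4 (5 mol%), CH2Cl2/MeOH 10:1, rt; then DBU (1,8-diazabicyclo[5.4.0]undec-7-ene, 0.3 equiv), CH2Cl2, rt
Reagents that add atoms: none
Why: Gold-catalysed Conia-ene-type 6-exo-dig carbocyclisation of the silyl enol ether onto the π-activated alkyne forms the C9–C10 bond (six-membered exo closure preferred over seven-membered endo); DBU then moves the exocyclic styrenyl double bond into conjugation, which erases the C10 centre and leaves the propargylic-derived C8 centre intact.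

Step 12
Reactants: 17 tetrasubstituted enone
Product: 19 (3R,5S,8R,9S)-9-(ArCH2)-3-(TBSO)-4,4,8,9-tetramethyl-Δ1(10)-octalin-1-yl triflate, via lithium enolate 18 (not isolated)
Conditions: Me2CuLi (3 equiv, from MeLi and CuI), Et2O, −30 to 0 °C; then N-(5-chloropyridin-2-yl)bis(trifluoromethanesulfonimide), THF, −78 °C to rt
Reagents that add atoms: lithium dimethylcuprate [Li+].C[Cu-]C; N-(5-chloropyridin-2-yl)bis(trifluoromethanesulfonimide) FC(F)(F)S(=O)(=O)N(c1ccc(Cl)cn1)S(=O)(=O)C(F)(F)F
Why: Organocuprate conjugate addition to an s-cis alkylidene ketone; ring fusion locks ring B in the half-chair with H5 pseudoaxial, so the chair-like axial trajectory places the methyl on C9 on the face of H5 (9S, cis to H5 and to the C8 methyl, CH2Ar equatorial), and the resulting C1=C10 enolate is O-triflated.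

Step 13
Reactants: 19 enol triflate
Product: 20 (3R,5R,8R,9S)-9-(ArCH2)-3-(TBSO)-4,4,8,9-tetramethyl-Δ1(10)-octalin
Conditions: Pd(OAc)2 (5 mol%), PPh3 (10 mol%), HCO2H (3 equiv), n-Bu3N (4 equiv), DMF, 60 °C
Reagents that add atoms: none
Why: Palladium-catalysed formate reduction of an enol triflate (oxidative addition, formate decarboxylation, C–H reductive elimination) delivers the trisubstituted C1=C10 alkene without migration.

Step 14
Reactants: 20 tetrasilyl ether
Product: 21 (3R,5R,8R,9S)-tetraol: 2-[(decalinyl)methyl]-5-(hydroxymethyl)benzene-1,3-diol bearing the 3-hydroxyl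
Conditions: tetrabutylammonium fluoride (6 equiv), THF, 0 to 45 °C; aq. NH4Cl
Reagents that add atoms: none
Why: Fluoride cleaves the two aryl, one benzylic and one hindered secondary silyl ether under non-acidic conditions, so the phenol cannot add to the alkene.

Step 15
Reactants: 21 tetraol
Product: 22 target CNP0348277.2
Conditions: MgCl2 (3 equiv), Et3N (6 equiv), paraformaldehyde (4 equiv), MeCN, 70 °C; pH 5 buffer work-up
Reagents that add atoms: formaldehyde (as paraformaldehyde) C=O
Why: Magnesium phenoxide-directed ortho-formylation (Casnati–Skattebøl type: ortho-hydroxymethylation, then hydride transfer to a second formaldehyde); the two free ring positions are equivalent and each is ortho to a hydroxyl, so one mono-aldehyde results, and the medium stays non-acidic.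

## Compound list

1 | 4,4-dimethylcyclohexa-2,5-dien-1-one | CC1(C)C=CC(=O)C=C1 | starting material
2 | (5R)-4,4-dimethyl-5-(4,4,5,5-tetramethyl-1,3,2-dioxaborolan-2-yl)cyclohex-2-en-1-one | O=C1C[C@@H](B2OC(C)(C)C(C)(C)O2)C(C)(C)C=C1 | intermediate
3 | (5R)-5-hydroxy-4,4-dimethylcyclohex-2-en-1-one | O=C1C[C@@H](O)C(C)(C)C=C1 | intermediate
4 | (5R)-5-(tert-butyldimethylsilyloxy)-4,4-dimethylcyclohex-2-en-1-one | O=C1C[C@@H](O[Si](C)(C)C(C)(C)C)C(C)(C)C=C1 | intermediate
5 | 3,5-dihydroxybenzoic acid | OC(=O)c1cc(O)cc(O)c1 | starting material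
6 | 4-bromo-3,5-dihydroxybenzoic acid | OC(=O)c1cc(O)c(Br)c(O)c1 | intermediate
7 | 2-bromo-5-(hydroxymethyl)benzene-1,3-diol | OCc1cc(O)c(Br)c(O)c1 | intermediate
8 | 2-bromo-1,3-bis(TBSO)-5-(TBSOCH2)benzene (ArBr) | CC(C)(C)[Si](C)(C)OCc1cc(O[Si](C)(C)C(C)(C)C)c(Br)c(O[Si](C)(C)C(C)(C)C)c1 | intermediate
9 | (3R)-3-methyloxolan-2-one | C[C@@H]1CCOC1=O | starting material
10 | (3R)-3-methyloxolan-2-ol (anomer mixture) | C[C@@H]1CCOC1O | intermediate
11 | (3R)-3-methylpent-4-yn-1-ol | OCC[C@@H](C)C#C | intermediate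
12 | (3R)-5-Ar-3-methylpent-4-yn-1-ol | OCC[C@@H](C)C#Cc1c(O[Si](C)(C)C(C)(C)C)cc(CO[Si](C)(C)C(C)(C)C)cc1O[Si](C)(C)C(C)(C)C | intermediate
13 | (3R)-5-Ar-1-iodo-3-methylpent-4-yne | ICC[C@@H](C)C#Cc1c(O[Si](C)(C)C(C)(C)C)cc(CO[Si](C)(C)C(C)(C)C)cc1O[Si](C)(C)C(C)(C)C | intermediate
14 | [(3R)-5-Ar-3-methylpent-4-ynyl]magnesium iodide | I[Mg]CC[C@@H](C)C#Cc1c(O[Si](C)(C)C(C)(C)C)cc(CO[Si](C)(C)C(C)(C)C)cc1O[Si](C)(C)C(C)(C)C | intermediate
15 | trimethylsilyl enol ether (3R,5R,8R; C1=C10) of the 5-alkylated ketone | C[C@H](CC[C@@H]1C=C(O[Si](C)(C)C)C[C@@H](O[Si](C)(C)C(C)(C)C)C1(C)C)C#Cc1c(O[Si](C)(C)C(C)(C)C)cc(CO[Si](C)(C)C(C)(C)C)cc1O[Si](C)(C)C(C)(C)C | intermediate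
16 | (3R,5R,8R)-9-(arylmethylidene)-3-(TBSO)-4,4,8-trimethyldecal-1-one (C10 epimers, alkene geometry not fixed) | C[C@@H]1CC[C@@H]2C(C(=O)C[C@@H](O[Si](C)(C)C(C)(C)C)C2(C)C)C1=Cc1c(O[Si](C)(C)C(C)(C)C)cc(CO[Si](C)(C)C(C)(C)C)cc1O[Si](C)(C)C(C)(C)C | intermediate
17 | (3R,5S,8R)-9-(ArCH2)-3-(TBSO)-4,4,8-trimethyl-Δ9(10)-octal-1-one | C[C@@H]1CC[C@@H]2C(=C1Cc1c(O[Si](C)(C)C(C)(C)C)cc(CO[Si](C)(C)C(C)(C)C)cc1O[Si](C)(C)C(C)(C)C)C(=O)C[C@@H](O[Si](C)(C)C(C)(C)C)C2(C)C | intermediate
18 | lithium C1=C10 enolate of the 9-methylated ketone (3R,5S,8R,9S) | C[C@@H]1CC[C@@H]2C(=C(O[Li])C[C@@H](O[Si](C)(C)C(C)(C)C)C2(C)C)[C@@]1(C)Cc1c(O[Si](C)(C)C(C)(C)C)cc(CO[Si](C)(C)C(C)(C)C)cc1O[Si](C)(C)C(C)(C)C | intermediate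
19 | C1 enol triflate (3R,5S,8R,9S) | C[C@@H]1CC[C@@H]2C(=C(OS(=O)(=O)C(F)(F)F)C[C@@H](O[Si](C)(C)C(C)(C)C)C2(C)C)[C@@]1(C)Cc1c(O[Si](C)(C)C(C)(C)C)cc(CO[Si](C)(C)C(C)(C)C)cc1O[Si](C)(C)C(C)(C)C | intermediate
20 | tetra-TBS ether of 21 (3R,5R,8R,9S) | C[C@@H]1CC[C@@H]2C(=CC[C@@H](O[Si](C)(C)C(C)(C)C)C2(C)C)[C@@]1(C)Cc1c(O[Si](C)(C)C(C)(C)C)cc(CO[Si](C)(C)C(C)(C)C)cc1O[Si](C)(C)C(C)(C)C | intermediate
21 | deformyl target (3R,5R,8R,9S)-tetraol | C[C@@H]1CC[C@@H]2C(=CC[C@@H](O)C2(C)C)[C@@]1(C)Cc1c(O)cc(CO)cc1O | intermediate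
22 | CNP0348277.2 | C[C@@H]1CC[C@@H]2C(=CC[C@@H](O)C2(C)C)[C@@]1(C)Cc1c(O)cc(CO)c(C=O)c1O | target

## Step count and risks

Total steps: 15. Longest linear sequence: 11 steps (5 → 6 → 7 → 8 → 12 → 13 → 15 → 17 → 19 → 20 → 21 → 22).

The three steps most likely to fail:

Step 1 (desymmetrising borylation: enantioselectivity, and double borylation of the second enone arm). The fallback sets out from 1. Asymmetric nucleophilic epoxidation with aqueous H2O2 and 9-amino-9-deoxy-epi-quinine bis(trifluoroacetate) (10 mol%, dioxane, 30 °C) breaks the symmetry instead and gives (1S,6S)-5,5-dimethyl-7-oxabicyclo[4.1.0]hept-3-en-2-one F1. Reductive opening of the epoxy ketone at the α-carbon with sodium phenylselenide ((PhSe)2, NaBH4, AcOH, EtOH, 0 °C) keeps the β C–O bond and comes back to the route at 3.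

Step 11 (gold carbocyclisation: the electron-rich aryl group could steer attack to the aryl-bearing alkyne carbon, giving a seven-membered ring, or the alkyne could be solvated by methanol). The fallback sets out from 15. N-Iodosuccinimide (THF, −78 °C) converts the silyl enol ether into the C10 α-iodo ketone F2. Slow addition of (Me3Si)3SiH with Et3B/air (toluene, 0 °C to rt) generates the α-keto radical, which closes 6-exo-dig onto the alkyne, the ring size and the aryl-stabilised vinyl radical both favouring this mode. Hydrogen abstraction gives 16, where the route is rejoined; DBU then gives 17 as before.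

Step 12 (cuprate addition to a hindered tetrasubstituted enone: low conversion, or attack from the wrong face of C9). The fallback sets out from 17. LiBH(s-Bu)3 (THF, −78 °C) gives the axial 1α-allylic alcohol F3 by equatorial hydride delivery. PhNCO with Et3N gives the N-phenylcarbamate F4. Deprotonation with MeLi, then CuI and a second equivalent of MeLi (THF, −78 to 0 °C), delivers methyl from the carbamate-bound copper in a syn-SN2′ substitution to the same face of C9 and forms the C1=C10 alkene directly. This comes back to the route at 20, bypassing 19 and step 13.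

Further compounds

F1 | step 1 | (1S,6S)-5,5-dimethyl-7-oxabicyclo[4.1.0]hept-3-en-2-one | O=C1[C@H]2O[C@H]2C(C)(C)C=C1
F2 | step 11 | (3R,5S)-3-(TBSO)-2-iodo-4,4-dimethyl-5-[(3R)-5-Ar-3-methylpent-4-ynyl]cyclohexanone, iodine at C10 (epimer mixture) | C[C@H](CC[C@@H]1C(I)C(=O)C[C@@H](O[Si](C)(C)C(C)(C)C)C1(C)C)C#Cc1c(O[Si](C)(C)C(C)(C)C)cc(CO[Si](C)(C)C(C)(C)C)cc1O[Si](C)(C)C(C)(C)C
F3 | step 12 | (1S,3R,5S,8R)-9-(ArCH2)-3-(TBSO)-4,4,8-trimethyl-Δ9(10)-octalin-1-ol | C[C@@H]1CC[C@@H]2C(=C1Cc1c(O[Si](C)(C)C(C)(C)C)cc(CO[Si](C)(C)C(C)(C)C)cc1O[Si](C)(C)C(C)(C)C)[C@@H](O)C[C@@H](O[Si](C)(C)C(C)(C)C)C2(C)C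
F4 | step 12 | N-phenylcarbamate of F3 | C[C@@H]1CC[C@@H]2C(=C1Cc1c(O[Si](C)(C)C(C)(C)C)cc(CO[Si](C)(C)C(C)(C)C)cc1O[Si](C)(C)C(C)(C)C)[C@@H](OC(=O)Nc1ccccc1)C[C@@H](O[Si](C)(C)C(C)(C)C)C2(C)C
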